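**Plan**

1. Atom labels used below: five-membered ring C1 (methyl-bearing fusion carbon)–C2–C3–C4 (isopropyl carbinol)–C5 (fusion CH); seven-membered ring C5–C6 (ester-bearing)–C7=C8(Me)–C9–C10–C1. Systematic names carry their own locants.
2. Retrosynthetic cuts, in order: the C6–O acyl bond (isovanillate), the C4–isopropyl bond (back to a C4 ketone), the C6–C7 bond (aldehyde plus (Z)-alkenyl iodide), then the C1–C5 bond (carbenoid C–H insertion). The open chain comes from (R)-citronellyl bromide, propyne and ethyl diazoacetate.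
3. Feature used: C1 carries a methyl group and two CH2CH2 arms, which is the substitution of the citronellyl stereocentre, and it is the fifth atom counted from C5 through C4, C3 and C2. C5 is flanked by the oxygen-bearing carbons C4 and C6, so it can be an acceptor carbenoid between a ketone (C4) and an ester (C6) and insert into the C1–H bond.
4. Forward order: chain assembly, cyclopentanone first (C1–C5), then the cycloheptene (C6–C7) onto the preinstalled (Z)-alkenyl iodide, then isopropyl at C4 and the aryl ester at C6.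
5. Stereochemistry: C1 from citronellyl (retention in the insertion); C5 by catalyst-controlled dynamic kinetic hydrogenation of the β-keto ester, which fixes the cis ring fusion; C6 and C4 by attack on the convex face of the cis-fused bicycle (hydride at C6, isopropyl at C4).

Key step: step 5

Remark: the target SMILES places the C5 hydrogen and the C1 methyl group on the same face (cis-fused hydroazulene); the ester alkyl group is a spectator, so commercial ethyl diazoacetate is used.

**Route**

Step 1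
Reactants: 1 (R)-citronellyl bromide; 2 propyne
Product: 6 (1Z,5R)-1-iodo-2,5,9-trimethyldeca-1,8-diene, via citronellylmagnesium bromide 3 (not isolated), via citronellylcopper 4 (not isolated), via alkenylcopper 5 (not isolated)
Conditions: Mg, Et2O; CuBr·SMe2, Et2O/Me2S, −45 °C; propyne (excess), −25 °C; I2, THF, −78 °C to 0 °C
Reagents that add atoms: iodine, II
Why: Normant carbocupration of propyne is a syn addition that puts the citronellyl chain on the internal carbon and copper cis to it on the terminal carbon, and iodinolysis with retention should give the (Z)-alkenyl iodide without touching the stereocentre.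

Step 2
Reactants: 6 (1Z,5R)-1-iodo-2,5,9-trimethyldeca-1,8-diene
Product: 8 (4S,7Z)-8-iodo-4,7-dimethyloct-7-enal, via ozonide 7 (not isolated)
Conditions: O3, CH2Cl2, −78 °C, Sudan Red 7B end point; then PPh3, −78 °C to rt
Reagents that add atoms: ozone, [O-][O+]=O
Why: Ozonolysis with reductive work-up should cleave the electron-rich trisubstituted alkene much faster than the iodine-deactivated alkenyl iodide when ozone delivery is stopped at the dye end point.

Step 3
Reactants: 8 (4S,7Z)-8-iodo-4,7-dimethyloct-7-enal; 9 ethyl diazoacetate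
Product: 10 ethyl (6S,9Z)-10-iodo-6,9-dimethyl-3-oxodec-9-enoate
Conditions: SnCl2 (10 mol%), CH2Cl2, rt
Reagents that add atoms: none
Why: Roskamp homologation, in which SnCl2-promoted addition of the diazoacetate to the aldehyde is followed by a 1,2-hydride shift with loss of N2, should give the β-keto ester directly.

Step 4
Reactants: 10 ethyl (6S,9Z)-10-iodo-6,9-dimethyl-3-oxodec-9-enoate
Product: 11 ethyl (6S,9Z)-2-diazo-10-iodo-6,9-dimethyl-3-oxodec-9-enoate
Conditions: 4-acetamidobenzenesulfonyl azide, Et3N, MeCN, 0 °C to rt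
Reagents that add atoms: 4-acetamidobenzenesulfonyl azide, CC(=O)Nc1ccc(cc1)S(=O)(=O)N=[N+]=[N-]
Why: Regitz diazo transfer to the doubly activated methylene of a β-keto ester is a standard, mild reaction.

Step 5
Reactants: 11 ethyl (6S,9Z)-2-diazo-10-iodo-6,9-dimethyl-3-oxodec-9-enoate
Product: 12 ethyl (1R,2R)-2-[(3Z)-4-iodo-3-methylbut-3-en-1-yl]-2-methyl-5-oxocyclopentane-1-carboxylate
Conditions: Rh2(OAc)4 (1 mol%), CH2Cl2, rt, slow addition of 11
Reagents that add atoms: none
Why: Rh2(OAc)4 expels N2 from 11 to give an acceptor-substituted rhodium carbenoid at C5, which engages the C1–H bond in a concerted three-centre transition state that forms C1–C5 and releases the catalyst; the closest known reaction type is the dirhodium-catalysed intramolecular 1,5 C–H insertion of 2-diazo-3-oxo esters into tertiary C–H bonds. The ring closed is the cyclopentanone C1–C2–C3–C4–C5, formed by 1,5 insertion through a six-centre array that includes the transferred hydrogen. C1 becomes quaternary with retention, so its configuration is dictated by the citronellyl stereocentre, while C5 is created between two carbonyl groups and stays epimerisable (the drawn isomer is one of two interconverting forms that step 6 resolves). The step needs site selectivity for the C1–H bond, which is secured because it is the only C–H bond that gives a five-membered ring, it is the most electron-rich C–H bond within reach, and the carbenoid carbon has no neighbouring hydrogen for a 1,2-shift. Chemoselectivity over the alkenyl iodide is expected because that alkene is remote from the carbenoid and electron-poor.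

Step 6
Reactants: 12 ethyl (1R,2R)-2-[(3Z)-4-iodo-3-methylbut-3-en-1-yl]-2-methyl-5-oxocyclopentane-1-carboxylate
Product: 13 ethyl (1R,2R,5R)-5-hydroxy-2-[(3Z)-4-iodo-3-methylbut-3-en-1-yl]-2-methylcyclopentane-1-carboxylate
Conditions: [RuCl(C6H6)((R)-BINAP)]Cl (1 mol%), H2 (100 atm), CH2Cl2, 50 °C
Reagents that add atoms: none
Why: Noyori asymmetric hydrogenation with dynamic kinetic resolution: C5 epimerises rapidly in the β-keto ester, the (R)-BINAP ruthenium chelate selects the carbonyl face and reduces the matching C5 epimer, and by analogy with 2-alkoxycarbonylcyclopentanones this should give the trans hydroxy ester with C4 and C5 (ester cis to the side chain) both set by the catalyst, since the two similar-sized C1 substituents exert little bias of their own.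

Step 7
Reactants: 13 ethyl (1R,2R,5R)-5-hydroxy-2-[(3Z)-4-iodo-3-methylbut-3-en-1-yl]-2-methylcyclopentane-1-carboxylate
Product: 14 ethyl (1R,2R,5R)-2-[(3Z)-4-iodo-3-methylbut-3-en-1-yl]-2-methyl-5-[(triethylsilyl)oxy]cyclopentane-1-carboxylate
Conditions: Et3SiCl, imidazole, DMF, 0 °C to rt
Reagents that add atoms: chlorotriethylsilane, CC[Si](Cl)(CC)CC
Why: Standard silylation of a secondary alcohol, with the triethylsilyl group chosen because it can later be removed in the presence of a tert-butyldimethylsilyl ether.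

Step 8
Reactants: 14 ethyl (1R,2R,5R)-2-[(3Z)-4-iodo-3-methylbut-3-en-1-yl]-2-methyl-5-[(triethylsilyl)oxy]cyclopentane-1-carboxylate
Product: 15 (1R,2R,5R)-2-[(3Z)-4-iodo-3-methylbut-3-en-1-yl]-2-methyl-5-[(triethylsilyl)oxy]cyclopentane-1-carbaldehyde
Conditions: i-Bu2AlH (1.1 equiv), CH2Cl2, −78 °C; aq. potassium sodium tartrate
Reagents that add atoms: none
Why: Partial reduction of a hindered ester with i-Bu2AlH at low temperature stops at the aldehyde oxidation level, and the aldehyde sits trans to the adjacent silyloxy group, the thermodynamically preferred arrangement, so C5 should not drift.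

Step 9
Reactants: 15 (1R,2R,5R)-2-[(3Z)-4-iodo-3-methylbut-3-en-1-yl]-2-methyl-5-[(triethylsilyl)oxy]cyclopentane-1-carbaldehyde
Product: 17 (3R,3aS,8aR)-6,8a-dimethyl-3-[(triethylsilyl)oxy]-1,2,3,3a,4,7,8,8a-octahydroazulen-4-ol (both epimers at the new carbinol carbon), via alkenylchromium dichloride 16 (not isolated)
Conditions: CrCl2 (8 equiv), NiCl2 (2 mol%), degassed DMSO, rt, high dilution
Reagents that add atoms: none
Why: Intramolecular Nozaki–Hiyama–Kishi reaction, in which the nickel-catalysed alkenylchromium species adds chemoselectively to the aldehyde, should close the seven-membered ring (C6–C7) with cis fusion because the aldehyde and the side chain sit on the same face of the cyclopentane; the C6 configuration is not relied on and is erased in step 10.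

Step 10
Reactants: 17 (3R,3aS,8aR)-6,8a-dimethyl-3-[(triethylsilyl)oxy]-1,2,3,3a,4,7,8,8a-octahydroazulen-4-ol
Product: 18 (3R,3aR,8aR)-6,8a-dimethyl-3-[(triethylsilyl)oxy]-2,3,3a,7,8,8a-hexahydroazulen-4(1H)-one
Conditions: Pr4N[RuO4] (5 mol%), N-methylmorpholine N-oxide, 4 Å MS, CH2Cl2, rt
Reagents that add atoms: none
Why: Ley–Griffith oxidation converges both allylic alcohol epimers to one enone under neutral conditions that should neither epimerise C5 nor eliminate the β-silyloxy group.

Step 11
Reactants: 18 (3R,3aR,8aR)-6,8a-dimethyl-3-[(triethylsilyl)oxy]-2,3,3a,7,8,8a-hexahydroazulen-4(1H)-one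
Product: 19 (3R,3aS,4R,8aR)-6,8a-dimethyl-3-[(triethylsilyl)oxy]-1,2,3,3a,4,7,8,8a-octahydroazulen-4-ol
Conditions: NaBH4, CeCl3·7H2O, MeOH, −78 °C
Reagents that add atoms: none
Why: Luche 1,2-reduction, in which hydride should add to the convex face of the cis-fused enone (the face of the C5 hydrogen, away from the five-membered ring), placing the C6 hydrogen cis to the C5 hydrogen and giving the (R)-carbinol.

Step 12
Reactants: 19 (3R,3aS,4R,8aR)-6,8a-dimethyl-3-[(triethylsilyl)oxy]-1,2,3,3a,4,7,8,8a-octahydroazulen-4-ol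
Product: 20 (3R,3aR,4R,8aR)-4-[(tert-butyldimethylsilyl)oxy]-6,8a-dimethyl-3-[(triethylsilyl)oxy]-1,2,3,3a,4,7,8,8a-octahydroazulene
Conditions: t-BuMe2SiOTf, 2,6-lutidine, CH2Cl2, −78 °C to 0 °C
Reagents that add atoms: tert-butyldimethylsilyl trifluoromethanesulfonate, CC(C)(C)[Si](C)(C)OS(=O)(=O)C(F)(F)F
Why: Silyl triflate with a hindered pyridine base is the standard way to silylate a hindered secondary alcohol and leaves the triethylsilyl ether intact.

Step 13
Reactants: 20 (3R,3aR,4R,8aR)-4-[(tert-butyldimethylsilyl)oxy]-6,8a-dimethyl-3-[(triethylsilyl)oxy]-1,2,3,3a,4,7,8,8a-octahydroazulene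
Product: 21 (3R,3aR,4R,8aR)-4-[(tert-butyldimethylsilyl)oxy]-6,8a-dimethyl-1,2,3,3a,4,7,8,8a-octahydroazulen-3-ol
Conditions: pyridinium p-toluenesulfonate (cat.), MeOH/CH2Cl2, 0 °C
Reagents that add atoms: none
Why: Acid-catalysed methanolysis removes a triethylsilyl ether much faster than a tert-butyldimethylsilyl ether, a well-used selective desilylation.

Step 14
Reactants: 21 (3R,3aR,4R,8aR)-4-[(tert-butyldimethylsilyl)oxy]-6,8a-dimethyl-1,2,3,3a,4,7,8,8a-octahydroazulen-3-ol
Product: 22 (3aR,8R,8aS)-8-[(tert-butyldimethylsilyl)oxy]-3a,6-dimethyl-3,3a,4,5,8,8a-hexahydroazulen-1(2H)-one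
Conditions: Pr4N[RuO4] (5 mol%), N-methylmorpholine N-oxide, 4 Å MS, CH2Cl2, rt
Reagents that add atoms: none
Why: Ley–Griffith oxidation gives the C4 ketone under neutral conditions that should preserve the C5 stereocentre lying between the ketone and the silyloxy carbon.

Step 15
Reactants: 22 (3aR,8R,8aS)-8-[(tert-butyldimethylsilyl)oxy]-3a,6-dimethyl-3,3a,4,5,8,8a-hexahydroazulen-1(2H)-one
Product: 23 (3R,3aS,4R,8aR)-4-[(tert-butyldimethylsilyl)oxy]-6,8a-dimethyl-3-(propan-2-yl)-1,2,3,3a,4,7,8,8a-octahydroazulen-3-ol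
Conditions: CeCl3 (anhydrous), i-PrMgCl, THF, −78 °C
Reagents that add atoms: isopropylmagnesium chloride, CC(C)[Mg]Cl
Why: Organocerium addition, whose low basicity suppresses enolisation and β-elimination, should deliver isopropyl to the convex face of the cis-fused ketone, anti to the C5–C6 bond, giving the (R)-carbinol with the hydroxyl cis to C6.

Step 16
Reactants: 23 (3R,3aS,4R,8aR)-4-[(tert-butyldimethylsilyl)oxy]-6,8a-dimethyl-3-(propan-2-yl)-1,2,3,3a,4,7,8,8a-octahydroazulen-3-ol
Product: 24 (3R,3aS,4R,8aR)-6,8a-dimethyl-3-(propan-2-yl)-1,2,3,3a,4,7,8,8a-octahydroazulene-3,4-diol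
Conditions: Bu4NF, THF, 0 °C to rt
Reagents that add atoms: none
Why: Fluoride-mediated desilylation frees the secondary allylic hydroxyl without affecting the tertiary alcohol or the alkene.

Step 17
Reactants: 25 isovanillic acid
Product: 26 3-acetoxy-4-methoxybenzoic acid
Conditions: Ac2O, H2SO4 (cat.), 60 °C; then water
Reagents that add atoms: acetic anhydride, CC(=O)OC(C)=O
Why: Acid-catalysed O-acetylation of the phenol with acetic anhydride masks it so that the acid cannot acylate itself in the esterification.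

Step 18
Reactants: 24 (3R,3aS,4R,8aR)-6,8a-dimethyl-3-(propan-2-yl)-1,2,3,3a,4,7,8,8a-octahydroazulene-3,4-diol; 26 3-acetoxy-4-methoxybenzoic acid
Product: 27 (3R,3aS,4R,8aR)-3-hydroxy-6,8a-dimethyl-3-(propan-2-yl)-1,2,3,3a,4,7,8,8a-octahydroazulen-4-yl 3-acetoxy-4-methoxybenzoate
Conditions: DCC, DMAP, CH2Cl2, rt
Reagents that add atoms: none
Why: Steglich esterification acylates the secondary allylic hydroxyl, while the tertiary hydroxyl is too hindered to react.

Step 19
Reactants: 27 (3R,3aS,4R,8aR)-3-hydroxy-6,8a-dimethyl-3-(propan-2-yl)-1,2,3,3a,4,7,8,8a-octahydroazulen-4-yl 3-acetoxy-4-methoxybenzoate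
Product: 28 (3R,3aS,4R,8aR)-3-hydroxy-6,8a-dimethyl-3-(propan-2-yl)-1,2,3,3a,4,7,8,8a-octahydroazulen-4-yl 3-hydroxy-4-methoxybenzoate
Conditions: K2CO3 (cat.), MeOH, 0 °C
Reagents that add atoms: none
Why: Base-catalysed methanolysis (transesterification) cleaves the aryl acetate far faster than the hindered, electron-rich benzoate ester of the secondary alcohol.

**Compound list**

1 | (R)-citronellyl bromide, (6R)-8-bromo-2,6-dimethyloct-2-ene | BrCC[C@H](C)CCC=C(C)C | starting material
2 | propyne | CC#C | starting material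
3 | citronellylmagnesium bromide, [(3R)-3,7-dimethyloct-6-en-1-yl]magnesium bromide | Br[Mg]CC[C@H](C)CCC=C(C)C | intermediate
4 | citronellylcopper, [(3R)-3,7-dimethyloct-6-en-1-yl]copper | [Cu]CC[C@H](C)CCC=C(C)C | intermediate
5 | alkenylcopper, [(1Z,5R)-2,5,9-trimethyldeca-1,8-dien-1-yl]copper | [Cu]/C=C(C)\CC[C@H](C)CCC=C(C)C | intermediate
6 | (1Z,5R)-1-iodo-2,5,9-trimethyldeca-1,8-diene | I/C=C(C)\CC[C@H](C)CCC=C(C)C | intermediate
7 | ozonide, 3-[(3S,6Z)-7-iodo-3,6-dimethylhept-6-en-1-yl]-5,5-dimethyl-1,2,4-trioxolane (both epimers at the ring carbon) | I/C=C(C)\CC[C@H](C)CCC1OOC(C)(C)O1 | intermediate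
8 | (4S,7Z)-8-iodo-4,7-dimethyloct-7-enal | I/C=C(C)\CC[C@H](C)CCC=O | intermediate
9 | ethyl diazoacetate | CCOC(=O)C=[N+]=[N-] | starting material
10 | ethyl (6S,9Z)-10-iodo-6,9-dimethyl-3-oxodec-9-enoate | CCOC(=O)CC(=O)CC[C@@H](C)CC/C(C)=C\I | intermediate
11 | ethyl (6S,9Z)-2-diazo-10-iodo-6,9-dimethyl-3-oxodec-9-enoate | CCOC(=O)C(=[N+]=[N-])C(=O)CC[C@@H](C)CC/C(C)=C\I | intermediate
12 | ethyl (1R,2R)-2-[(3Z)-4-iodo-3-methylbut-3-en-1-yl]-2-methyl-5-oxocyclopentane-1-carboxylate (ring C1 epimerisable) | CCOC(=O)[C@@H]1[C@](C)(CC/C(C)=C\I)CCC1=O | intermediate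
13 | ethyl (1R,2R,5R)-5-hydroxy-2-[(3Z)-4-iodo-3-methylbut-3-en-1-yl]-2-methylcyclopentane-1-carboxylate | CCOC(=O)[C@@H]1[C@](C)(CC/C(C)=C\I)CC[C@H]1O | intermediate
14 | ethyl (1R,2R,5R)-2-[(3Z)-4-iodo-3-methylbut-3-en-1-yl]-2-methyl-5-[(triethylsilyl)oxy]cyclopentane-1-carboxylate | CCOC(=O)[C@@H]1[C@](C)(CC/C(C)=C\I)CC[C@H]1O[Si](CC)(CC)CC | intermediate
15 | (1R,2R,5R)-2-[(3Z)-4-iodo-3-methylbut-3-en-1-yl]-2-methyl-5-[(triethylsilyl)oxy]cyclopentane-1-carbaldehyde | O=C[C@@H]1[C@](C)(CC/C(C)=C\I)CC[C@H]1O[Si](CC)(CC)CC | intermediate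
16 | alkenylchromium dichloride from 15 (C–I replaced by C–CrCl2, Z geometry kept) | O=C[C@@H]1[C@](C)(CC/C(C)=C\[Cr](Cl)Cl)CC[C@H]1O[Si](CC)(CC)CC | intermediate
17 | (3R,3aS,8aR)-6,8a-dimethyl-3-[(triethylsilyl)oxy]-1,2,3,3a,4,7,8,8a-octahydroazulen-4-ol (both epimers at azulene C4) | OC2C=C(C)CC[C@]3(C)CC[C@@H](O[Si](CC)(CC)CC)[C@H]23 | intermediate
18 | (3R,3aR,8aR)-6,8a-dimethyl-3-[(triethylsilyl)oxy]-2,3,3a,7,8,8a-hexahydroazulen-4(1H)-one | O=C2C=C(C)CC[C@]3(C)CC[C@@H](O[Si](CC)(CC)CC)[C@H]23 | intermediate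
19 | (3R,3aS,4R,8aR)-6,8a-dimethyl-3-[(triethylsilyl)oxy]-1,2,3,3a,4,7,8,8a-octahydroazulen-4-ol | O[C@@H]2C=C(C)CC[C@]3(C)CC[C@@H](O[Si](CC)(CC)CC)[C@H]23 | intermediate
20 | (3R,3aR,4R,8aR)-4-[(tert-butyldimethylsilyl)oxy]-6,8a-dimethyl-3-[(triethylsilyl)oxy]-1,2,3,3a,4,7,8,8a-octahydroazulene | CC(C)(C)[Si](C)(C)O[C@@H]2C=C(C)CC[C@]3(C)CC[C@@H](O[Si](CC)(CC)CC)[C@H]23 | intermediate
21 | (3R,3aR,4R,8aR)-4-[(tert-butyldimethylsilyl)oxy]-6,8a-dimethyl-1,2,3,3a,4,7,8,8a-octahydroazulen-3-ol | CC(C)(C)[Si](C)(C)O[C@@H]2C=C(C)CC[C@]3(C)CC[C@@H](O)[C@H]23 | intermediate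
22 | (3aR,8R,8aS)-8-[(tert-butyldimethylsilyl)oxy]-3a,6-dimethyl-3,3a,4,5,8,8a-hexahydroazulen-1(2H)-one | CC(C)(C)[Si](C)(C)O[C@@H]2C=C(C)CC[C@]3(C)CCC(=O)[C@H]23 | intermediate
23 | (3R,3aS,4R,8aR)-4-[(tert-butyldimethylsilyl)oxy]-6,8a-dimethyl-3-(propan-2-yl)-1,2,3,3a,4,7,8,8a-octahydroazulen-3-ol | CC(C)(C)[Si](C)(C)O[C@@H]2C=C(C)CC[C@]3(C)CC[C@@](O)(C(C)C)[C@H]23 | intermediate
24 | (3R,3aS,4R,8aR)-6,8a-dimethyl-3-(propan-2-yl)-1,2,3,3a,4,7,8,8a-octahydroazulene-3,4-diol | O[C@@H]2C=C(C)CC[C@]3(C)CC[C@@](O)(C(C)C)[C@H]23 | intermediate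
25 | isovanillic acid, 3-hydroxy-4-methoxybenzoic acid | COc1ccc(C(=O)O)cc1O | starting material
26 | 3-acetoxy-4-methoxybenzoic acid | COc1ccc(C(=O)O)cc1OC(C)=O | intermediate
27 | (3R,3aS,4R,8aR)-3-hydroxy-6,8a-dimethyl-3-(propan-2-yl)-1,2,3,3a,4,7,8,8a-octahydroazulen-4-yl 3-acetoxy-4-methoxybenzoate | COc1ccc(C(=O)O[C@@H]2C=C(C)CC[C@]3(C)CC[C@@](O)(C(C)C)[C@H]23)cc1OC(C)=O | intermediate
28 | (3R,3aS,4R,8aR)-3-hydroxy-6,8a-dimethyl-3-(propan-2-yl)-1,2,3,3a,4,7,8,8a-octahydroazulen-4-yl 3-hydroxy-4-methoxybenzoate (CNP0210850.1) | COc1ccc(C(=O)O[C@@H]2C=C(C)CC[C@]3(C)CC[C@@](O)(C(C)C)[C@H]23)cc1O | target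

**Step count**

Total: 19 steps. Longest linear sequence: 18 steps (steps 1–16, 18, 19); step 17 is a one-step side branch.

**Steps most likely to fail**

Step 6. The hydrogenation may be slowed by the quaternary carbon next to the chelating ester, the catalyst may not fully override the existing C1 stereocentre (poor selection between the two C5 epimers), or the C–I bond may be reduced under hydrogen pressure. The fallback sets out from 12 and replaces metal-catalysed hydrogenation by a biocatalytic dynamic kinetic reduction: a ketoreductase with NADPH and isopropanol recycling in aqueous buffer/DMSO, screened for the trans (1R,2R,5R) hydroxy ester. These conditions do not touch alkenyl iodides. The route is rejoined at 13 and no new compound arises (entry F0).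

Step 15. The isopropyl reagent may reduce the hindered ketone by β-hydride transfer, enolise it toward C5, or trigger β-elimination of the silyloxy group instead of adding. The fallback sets out from 22. Isopropenylmagnesium bromide with CeCl3 in THF at −78 °C (a smaller nucleophile with no β-hydrogen to transfer) should add from the same convex face to give (3S,3aS,4R,8aR)-4-[(tert-butyldimethylsilyl)oxy]-6,8a-dimethyl-3-(prop-1-en-2-yl)-1,2,3,3a,4,7,8,8a-octahydroazulen-3-ol F1. Hydrogenation of its 1,1-disubstituted alkene with RhCl(PPh3)3 and H2 in benzene, which should spare the trisubstituted ring alkene, returns to the route at 23.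

Step 11. Hydride delivery to the flexible cycloheptenone may show poor or reversed facial selectivity, for example if the silyloxy group at C4 shields the convex face. The fallback sets out from 18 and corrects C6 by inversion instead of by facial control. The epimeric alcohol (3R,3aS,4S,8aR)-6,8a-dimethyl-3-[(triethylsilyl)oxy]-1,2,3,3a,4,7,8,8a-octahydroazulen-4-ol F2 from the reduction is subjected to Mitsunobu inversion (4-nitrobenzoic acid, PPh3, diisopropyl azodicarboxylate, toluene). This gives (3R,3aS,4R,8aR)-6,8a-dimethyl-3-[(triethylsilyl)oxy]-1,2,3,3a,4,7,8,8a-octahydroazulen-4-yl 4-nitrobenzoate F3. Methanolysis with K2CO3 in MeOH then rejoins the route at 19.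

Further compounds
F0 | step 6 | none | none
F1 | step 15 | (3S,3aS,4R,8aR)-4-[(tert-butyldimethylsilyl)oxy]-6,8a-dimethyl-3-(prop-1-en-2-yl)-1,2,3,3a,4,7,8,8a-octahydroazulen-3-ol | CC(C)(C)[Si](C)(C)O[C@@H]2C=C(C)CC[C@]3(C)CC[C@@](O)(C(C)=C)[C@H]23
F2 | step 11 | (3R,3aS,4S,8aR)-6,8a-dimethyl-3-[(triethylsilyl)oxy]-1,2,3,3a,4,7,8,8a-octahydroazulen-4-ol | O[C@H]2C=C(C)CC[C@]3(C)CC[C@@H](O[Si](CC)(CC)CC)[C@H]23
F3 | step 11 | (3R,3aS,4R,8aR)-6,8a-dimethyl-3-[(triethylsilyl)oxy]-1,2,3,3a,4,7,8,8a-octahydroazulen-4-yl 4-nitrobenzoate | O=C(O[C@@H]2C=C(C)CC[C@]3(C)CC[C@@H](O[Si](CC)(CC)CC)[C@H]23)c1ccc(cc1)[N+](=O)[O-]
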